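## Retrosynthetic overview

1. All six C–Br bonds are cut first, since every free ring carbon of 1,1'-dimethyl-2,2'-bipyrrole is brominated in the last step. The two pyrroles (ring A: N1, C2–C5; ring B: N1', C2'–C5') are then traced back to two 3-pyrrolines by adding back two H2.
2. The strategy rests on the C3–C4 bond of ring A and the C3'–C4' bond of ring B. They lie opposite the nitrogen atoms and away from the C2–C2' junction, and the twofold symmetry of the skeleton makes them equivalent, so both are cut as alkenes at once.
3. This double ring-closing metathesis disconnection opens both rings to an acyclic tetraene, a hexa-1,5-diene-3,4-diamine whose nitrogens each carry methyl and allyl. Rings A and B form in one flask, one after the other, and no other ring is made.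
4. The tetraene is built around the C2–C2' bond bought in glyoxal. N-Allylmethylamine brings N1, N-CH3, C5 and C4, vinylmagnesium bromide brings C3, and benzotriazole serves as the temporary leaving group.

Key step: step 4

Remark on the chemistry: all intermediates that carry the two junction stereocentres are expected as meso/racemic mixtures. The meso form is named and drawn, and both series converge once the rings are aromatic. The target SMILES has no axial descriptor, so the hindered C2–C2' axis is taken as racemic.

## Route

Step 1
Reactants: 1 glyoxal (40 wt% in water); 2 1H-benzotriazole; 3 N-allylmethylamine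
Product: 4 meso-N,N'-diallyl-1,2-bis(1H-benzotriazol-1-yl)-N,N'-dimethylethane-1,2-diamine
Conditions: 1 (1 equiv), 2 (2 equiv), 3 (2 equiv), EtOH, rt, 16 h; filter or extract; dry azeotropically (toluene)
Reagents that add atoms: 1H-benzotriazole c1ccc2[nH]nnc2c1; N-allylmethylamine C=CCNC
Why: Benzotriazole-assisted double Mannich-type condensation: each aldehyde carbon of glyoxal condenses with the secondary amine to an iminium ion that benzotriazole traps as a stable aminal, and the two new stereocentres (like the benzotriazol-1-yl/2-yl isomerism) need no control because both carbons are ionised again in step 2.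

Step 2
Reactants: 4 bis(benzotriazolyl) diamine; 5 vinylmagnesium bromide
Product: 6 meso-(3R,4S)-N3,N4-diallyl-N3,N4-dimethylhexa-1,5-diene-3,4-diamine
Conditions: CH2=CHMgBr (5 equiv, 1.0 M in THF), THF, 0 °C to 40 °C, 16 h; H2O quench; 2 M NaOH wash; short-path distillation
Reagents that add atoms: vinylmagnesium bromide C=C[Mg]Br
Why: Grignard displacement of benzotriazole from α-aminoalkylbenzotriazoles: magnesium-assisted departure of each benzotriazolide gives an iminium ion that the vinyl nucleophile captures at carbon, the two stereocentres being set without control (meso plus racemic), which is harmless since both become sp2 in step 5.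

Step 3
Reactants: 6 tetraene diamine; 7 p-toluenesulfonic acid monohydrate
Product: 8 meso-N3,N4-diallyl-N3,N4-dimethylhexa-1,5-diene-3,4-diaminium bis(p-toluenesulfonate)
Conditions: p-TsOH·H2O (2.05 equiv), EtOAc/EtOH, 0 °C to rt; filter; dry in vacuo
Reagents that add atoms: p-toluenesulfonic acid monohydrate Cc1ccc(cc1)S(=O)(=O)O.O
Why: Brønsted acid–base salt formation: the sulfonic acid is strong enough to protonate both nitrogens of the vicinal diamine, and crystallisation of the salt also strips traces of benzotriazole and magnesium salts that would bind ruthenium in step 4, while the stereocentres are untouched.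

Step 4
Reactants: 8 tetraene bis(p-toluenesulfonate)
Product: 11 meso-1,1'-dimethyl-2,2',5,5'-tetrahydro-1H,1'H-2,2'-bipyrrole, via monocyclic triene bis(tosylate) 9 (not isolated), via bipyrrolinium bis(tosylate) 10 (not isolated)
Conditions: second-generation Grubbs catalyst RuCl2(H2IMes)(PCy3)(=CHPh) (2 × 2.5 mol%), CH2Cl2 (0.01 M), argon sparge, 40 °C, 12–24 h; then 2 M aq NaOH, CH2Cl2 extraction, careful concentration
Reagents that add atoms: none
Why: After loss of PCy3 the 14-electron ruthenium benzylidene exchanges onto the least hindered alkene, an N-allyl terminus, and the new alkylidene adds [2+2] to the vinyl group on the carbon next to that nitrogen; cycloreversion of the ruthenacyclobutane expels ethene and leaves the C3=C4 bond, and the same cycle in the other half of 9 makes C3'=C4' (Chauvin mechanism). The closest known reaction type is the ring-closing metathesis of protonated diallylamine-type dienes to 3-pyrrolinium salts, run here twice on one tetraene as in double ring-closing metathesis to linked bicycles. Ring A is closed at a carbon–carbon bond (C3=C4) from a 1,6-diene, and ring B is closed in the same mode at C3'=C4'. No stereocentre is created: C2 and C2' pass through untouched and each new alkene is Z by the constraint of the five-membered ring. Two selectivities are needed: the metal must stay free of nitrogen, which full protonation of both amines by the sulfonic acid secures, and each allyl must find the vinyl group of its own carbon (1,6-diene, five-membered ring) instead of that of the neighbouring carbon (1,7-diene, six-membered ring), which the shorter three-atom CH2–N–CH link between the partners favours kinetically. This choice is made only once, since after the first five-membered closure the remaining allyl group has no terminal partner left but its own vinyl group; high dilution and the argon purge of ethene hold back oligomerisation and re-opening.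

Step 5
Reactants: 11 bipyrroline
Product: 12 1,1'-dimethyl-1H,1'H-2,2'-bipyrrole
Conditions: activated MnO2 (15 equiv), CH2Cl2, N2, dark, rt to 40 °C; filter through Celite
Reagents that add atoms: none
Why: Dehydrogenative aromatisation of 3-pyrrolines with activated MnO2: the C2–H and C5–H bonds are both allylic and α to nitrogen and are removed easily with aromaticity as driving force, and as C2 and C2' become sp2 the meso and racemic series converge on one achiral bipyrrole.

Step 6
Reactants: 12 1,1'-dimethyl-2,2'-bipyrrole; 13 N-bromosuccinimide
Product: 14 3,3',4,4',5,5'-hexabromo-1,1'-dimethyl-1H,1'H-2,2'-bipyrrole (target)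
Conditions: NBS (6.3 equiv), THF, −78 °C to rt, dark
Reagents that add atoms: N-bromosuccinimide O=C1CCC(=O)N1Br
Why: Exhaustive electrophilic aromatic substitution (SEAr bromination) with NBS: the N-alkylpyrrole rings remain nucleophilic enough to take up bromine at C5, C4 and C3 in turn without a catalyst, no regiochemical choice arises because every free ring carbon is substituted, and cold, dark, initiator-free conditions keep radical bromination of N-CH3 out.

## Compound list

1 | glyoxal (40 wt% in water) | O=CC=O | starting material
2 | 1H-benzotriazole | c1ccc2[nH]nnc2c1 | starting material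
3 | N-allylmethylamine (N-methylprop-2-en-1-amine) | C=CCNC | starting material
4 | meso-N,N'-diallyl-1,2-bis(1H-benzotriazol-1-yl)-N,N'-dimethylethane-1,2-diamine (racemic diastereomer and benzotriazol-2-yl isomers alongside) | C=CCN(C)[C@@H](n1nnc2ccccc12)[C@@H](n1nnc2ccccc12)N(C)CC=C | intermediate
5 | vinylmagnesium bromide | C=C[Mg]Br | starting material
6 | meso-(3R,4S)-N3,N4-diallyl-N3,N4-dimethylhexa-1,5-diene-3,4-diamine (racemic diastereomer alongside) | C=CCN(C)[C@@H](C=C)[C@@H](C=C)N(C)CC=C | intermediate
7 | p-toluenesulfonic acid monohydrate | Cc1ccc(cc1)S(=O)(=O)O.O | starting material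
8 | meso-N3,N4-diallyl-N3,N4-dimethylhexa-1,5-diene-3,4-diaminium bis(p-toluenesulfonate) | C=CC[NH+](C)[C@@H](C=C)[C@@H](C=C)[NH+](C)CC=C.Cc1ccc(cc1)S(=O)(=O)[O-].Cc1ccc(cc1)S(=O)(=O)[O-] | intermediate
9 | monocyclic triene bis(tosylate): N-allyl-N-methyl-1-(1-methyl-2,5-dihydro-1H-pyrrol-2-yl)prop-2-en-1-amine, doubly protonated, relative configuration as in 8 | C=CC[NH+](C)[C@@H](C=C)[C@H]1C=CC[NH+]1C.Cc1ccc(cc1)S(=O)(=O)[O-].Cc1ccc(cc1)S(=O)(=O)[O-] | intermediate
10 | bipyrrolinium bis(tosylate): meso-1,1'-dimethyl-2,2',5,5'-tetrahydro-1H,1'H-2,2'-bipyrrole-1,1'-diium bis(p-toluenesulfonate) | C[NH+]1CC=C[C@@H]1[C@@H]1C=CC[NH+]1C.Cc1ccc(cc1)S(=O)(=O)[O-].Cc1ccc(cc1)S(=O)(=O)[O-] | intermediate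
11 | meso-(2R,2'S)-1,1'-dimethyl-2,2',5,5'-tetrahydro-1H,1'H-2,2'-bipyrrole (racemic diastereomer alongside) | CN1CC=C[C@@H]1[C@@H]1C=CCN1C | intermediate
12 | 1,1'-dimethyl-1H,1'H-2,2'-bipyrrole | Cn1cccc1-c1cccn1C | intermediate
13 | N-bromosuccinimide | O=C1CCC(=O)N1Br | starting material
14 | 3,3',4,4',5,5'-hexabromo-1,1'-dimethyl-1H,1'H-2,2'-bipyrrole | Cn1c(Br)c(Br)c(Br)c1-c1c(Br)c(Br)c(Br)n1C | target

## Step count and risks

Total step count: 6
Longest linear sequence: 6 steps (from 1 to 14)

**Step 4 (highest risk).**
- What may go wrong: proton loss from the weaker second ammonium site, or poor solubility of the dication in CH2Cl2, lets free amine bind and arrest the ruthenium alkylidene. The first closure may also leak onto the neighbouring vinyl group (six-membered mode) or into intermolecular metathesis.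
- Fallback: the same two C3=C4 closures are run on non-basic sulfinamide nitrogens, and the N-methyl groups are put on afterwards.
- It sets out from glyoxal 1, which is condensed with 2-methylpropane-2-sulfinamide (2 equiv of the enantiomer that leads to (3S,4S)-F2, anhydrous CuSO4, CH2Cl2) to the bis-sulfinimine N,N'-(ethane-1,2-diylidene)bis(2-methylpropane-2-sulfinamide) F1.
- Vinylmagnesium bromide 5 adds to both C=N bonds (CH2Cl2/toluene, −78 °C) to give the divinyl bis-sulfinamide F2. In the closed magnesium-chelate chair model the sulfinamide enantiomer decides the configuration at the two new stereocentres, and its sense is of no consequence.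
- NaH and allyl bromide in DMF give the N,N'-diallyl bis-sulfinamide tetraene F3.
- Second-generation Grubbs catalyst RuCl2(H2IMes)(PCy3)(=CHPh) in CH2Cl2 closes both rings to the bis(N-sulfinyl) bipyrroline F4.
- HCl in MeOH removes both sulfinyl groups to give the N-unsubstituted bipyrroline F5, handled as its dihydrochloride.
- Aqueous formaldehyde and NaBH(OAc)3 give the (2S,2'S)-N,N'-dimethyl bipyrroline F6. This is the C2-symmetric diastereomer of 11; it is dehydrogenated as in step 5 and comes back to the route at 12.

**Step 2.**
- What may go wrong: the basic Grignard reagent may deprotonate the intermediate iminium ion next to the carbon that still bears benzotriazole, which leads to elimination instead of addition. The reaction may also stall after the first displacement.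
- Fallback: a less basic, slimmer sp-carbon nucleophile is used, followed by partial reduction.
- It sets out from 4. Ethynylmagnesium bromide (THF, 0 °C to rt) displaces both benzotriazoles to give meso-N3,N4-diallyl-N3,N4-dimethylhexa-1,5-diyne-3,4-diamine F7, with its racemic diastereomer.
- Semi-hydrogenation of the two terminal alkynes comes back to the route at 6. Conditions are H2, stopped after uptake of 2 equiv, Pd/CaCO3 poisoned with Pb(OAc)2 (Lindlar catalyst), quinoline, EtOAc.

**Step 5.**
- What may go wrong: over-oxidation and oxidative oligomerisation of the electron-rich bipyrrole at its free α positions on the MnO2 surface, irreversible adsorption, and evaporative loss of the small diamine.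
- Fallback: the separate dehydrogenation is given up, and oxidation and halogenation are done by one reagent.
- It sets out from 11, which is treated with N-bromosuccinimide 13 (8.5 equiv, MeCN/CH2Cl2, −40 °C to rt, dark).
- N-Bromination of each tertiary amine, loss of HBr to the conjugated cyclic iminium ion and loss of a proton give each pyrrole. Each pyrrole is brominated as soon as it forms, so the oxidation-sensitive 12 never builds up.
- Any addition of bromine across C3=C4 followed by loss of HBr leads to the same perbrominated rings.
- NBS re-oxidises the bromide of any ammonium hydrobromide, so the amine is not blocked.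
- The fallback comes back to the route at 14 and makes no compound outside the list (F0).

## Further compounds

F1 | step 4 | N,N'-[(1E,2E)-ethane-1,2-diylidene]bis(2-methylpropane-2-sulfinamide) (C2-symmetric, one enantiomer; sulfinyl groups drawn without their configuration in F1–F4) | CC(C)(C)S(=O)/N=C/C=N/S(=O)C(C)(C)C
F2 | step 4 | N,N'-[(3S,4S)-hexa-1,5-diene-3,4-diyl]bis(2-methylpropane-2-sulfinamide) | CC(C)(C)S(=O)N[C@@H](C=C)[C@H](C=C)NS(=O)C(C)(C)C
F3 | step 4 | N,N'-diallyl-N,N'-[(3S,4S)-hexa-1,5-diene-3,4-diyl]bis(2-methylpropane-2-sulfinamide) | CC(C)(C)S(=O)N(CC=C)[C@@H](C=C)[C@H](C=C)N(CC=C)S(=O)C(C)(C)C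
F4 | step 4 | (2S,2'S)-1,1'-bis(tert-butylsulfinyl)-2,2',5,5'-tetrahydro-1H,1'H-2,2'-bipyrrole | CC(C)(C)S(=O)N1CC=C[C@H]1[C@@H]1C=CCN1S(=O)C(C)(C)C
F5 | step 4 | (2S,2'S)-2,2',5,5'-tetrahydro-1H,1'H-2,2'-bipyrrole | N1CC=C[C@H]1[C@@H]1C=CCN1
F6 | step 4 | (2S,2'S)-1,1'-dimethyl-2,2',5,5'-tetrahydro-1H,1'H-2,2'-bipyrrole | CN1CC=C[C@H]1[C@@H]1C=CCN1C
F7 | step 2 | meso-(3R,4S)-N3,N4-diallyl-N3,N4-dimethylhexa-1,5-diyne-3,4-diamine | C=CCN(C)[C@@H](C#C)[C@@H](C#C)N(C)CC=C
F0 | step 5 | none | none
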